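The central benzene ring is built last, around the hindered C8''–C2' biaryl bond, which is already in place. The feature exploited is C1'. This carbon is bonded to C2 of the dioxygenated chromone, is para to the C4' oxygen, and is flanked by the biaryl carbon C2' and by C6'–H. C2'–C6' and the C4' oxygen therefore map onto a 4-pyranone bearing the flavon-8-yl group at C2. C1' maps onto the methyl carbon of a 2-methylchromone. In one operation the chromone dienolate replaces the pyranone ring oxygen, forms C1'–C6' and C1'–C2', and releases the C4' phenol. The precursor is 2-(5,7,4'-trimethoxyflavon-8-yl)-4H-pyran-4-one, free at C6.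

Key step: step 6

Assumption: the target string holds no stereocentre and no axial descriptor. The C8''–C2' axis has three ortho substituents and is made without control, so it would be racemic if rotation is slow.

Atom labels: unprimed = 5,7-dihydroxychromone unit; primed = central ring; double-primed = methoxylated flavone unit; triple-primed = its anisyl ring.

Design points:
- After ring opening the chain is a hex-4-ene-1,3-dione that rests as its β-diketonate. A surplus of dienolate therefore serves as proton shuttle, and the mixture is heated before the quench.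
- LiN(SiMe3)2 is preferred to stronger amide bases, because C3''–H of a flavone can be lithiated.
- The enaminone on the way to the pyranone is not isolated.
- Pentamethylbenzene is added in the last step to keep benzyl cations off C6 and C8 of the phloroglucinol-type ring.

Step 1
Reactants: 1 5,7,4'-trimethoxyflavone
Product: 2 8-iodo-5,7-dimethoxy-2-(4-methoxyphenyl)chromen-4-one
Conditions: I2 (1.05 equiv), CF3CO2Ag, CH2Cl2, 0 °C to rt, dark
Reagents that add atoms: iodine, II
Why: Electrophilic aromatic iodination goes to the trioxygenated ring A, where C8 should be favoured once the 5-oxygen is methylated because C6 is wedged between two methoxy groups, and limiting the iodine guards against the 6,8-diiodide.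

Step 2
Reactants: 2 8-iodo-5,7-dimethoxy-2-(4-methoxyphenyl)chromen-4-one; 3 (±)-but-3-yn-2-ol
Product: 4 (±)-8-(3-hydroxybut-1-yn-1-yl)-5,7-dimethoxy-2-(4-methoxyphenyl)chromen-4-one
Conditions: PdCl2(PPh3)2 (cat.), CuI (cat.), Et3N, DMF, 60 °C
Reagents that add atoms: none
Why: Sonogashira coupling of an aryl iodide with a slim terminal alkyne tolerates the two ortho oxygens and the free alcohol, and the carbinol stereocentre comes in racemic from 3 and is erased in step 3.

Step 3
Reactants: 4 (±)-8-(3-hydroxybut-1-yn-1-yl)-5,7-dimethoxy-2-(4-methoxyphenyl)chromen-4-one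
Product: 5 5,7-dimethoxy-2-(4-methoxyphenyl)-8-(3-oxobut-1-yn-1-yl)chromen-4-one
Conditions: activated MnO2 (excess), CH2Cl2, rt
Reagents that add atoms: none
Why: Heterogeneous MnO2 oxidation is selective for the aryl-conjugated propargylic alcohol and leaves the chromone and the methyl ethers alone.

Step 4
Reactants: 5 5,7-dimethoxy-2-(4-methoxyphenyl)-8-(3-oxobut-1-yn-1-yl)chromen-4-one; 6 N,N-dimethylformamide dimethyl acetal
Product: 8 2-[5,7-dimethoxy-2-(4-methoxyphenyl)-4-oxochromen-8-yl]-4H-pyran-4-one, via enaminone 7 (not isolated)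
Conditions: 6, toluene, 90 °C; evaporate; then 2 M aq. HCl, THF, 50 °C
Reagents that add atoms: water, O
Why: Aminomethylenation of the acetyl CH3 gives enaminone 7, aqueous acid unmasks the β-ketoaldehyde enol whose oxygen adds 6-endo-dig to the activated triple bond (intramolecular oxa-Michael closure of an alkynyl 1,3-dicarbonyl, a standard 4-pyranone synthesis), and any methanol or dimethylamine adduct of the alkyne has the same oxidation level and should collapse to the same ring in the acid.

Step 5
Reactants: 9 5,7-dihydroxy-2-methylchromen-4-one (noreugenin)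
Product: 10 5,7-bis(benzyloxy)-2-methylchromen-4-one
Conditions: BnBr (3 equiv), K2CO3, DMF, 70 °C
Reagents that add atoms: benzyl bromide, BrCc1ccccc1
Why: Williamson etherification takes the acidic 7-OH quickly and, with excess halide and heat, also the hydrogen-bonded 5-OH, while carbonate is too weak to alkylate the C2 methyl group.

Step 6
Reactants: 8 2-[5,7-dimethoxy-2-(4-methoxyphenyl)-4-oxochromen-8-yl]-4H-pyran-4-one; 10 5,7-bis(benzyloxy)-2-methylchromen-4-one
Product: 13 5,7-bis(benzyloxy)-2-{2-[5,7-dimethoxy-2-(4-methoxyphenyl)-4-oxochromen-8-yl]-4-hydroxyphenyl}chromen-4-one, via lithium dienolate 11 (not isolated), via open-chain enedione 12 (not isolated)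
Conditions: 10 (1.5 equiv), LiN(SiMe3)2 (1.5 equiv), THF–DMPU, −78 °C; add 8, −78 °C to rt, then 60 °C; AcOH quench
Reagents that add atoms: none
Why: Proposed new method: the exocyclic carbon of dienolate 11 adds in a vinylogous Michael sense to C6 of 8, and the dihydropyranone enolate then expels the ring oxygen (E1cB, retro-oxa-Michael) to leave the lithium β-diketonate of enedione 12. Surplus 11 shuttles a proton away from C1', which is acidified by the enone on one side and the chromone on the other, and the delocalised anion can rotate about C5'–C6' to reach the cisoid geometry needed for closure. C1' then attacks the aryl ketone carbon C2' in a 6-exo-trig aldol closure, and loss of hydroxide with tautomerisation gives the C4' phenoxide, an irreversible aromatisation that should drain the reversible side equilibria (carbonyl adduct, reclosure through oxygen). The closest known reaction types are the amine-induced exchange of 4-pyranones into 4-pyridones and the carbanion-induced conversion of pyrylium salts and 2-pyranones into benzenes, all of them addition, ring-opening, ring-closure sequences. The step needs attack at C6 of the monocyclic pyranone, which is secured because C6 is its only unsubstituted β-position, C2 is screened by the di-ortho-substituted flavonyl group, C2'' of the flavone is aryl-blocked and deactivated by three methoxy donors, and a soft delocalised dienolate in THF–DMPU favours conjugate over carbonyl addition. No stereocentre is created and the biaryl axis is left uncontrolled.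

Step 7
Reactants: 13 5,7-bis(benzyloxy)-2-{2-[5,7-dimethoxy-2-(4-methoxyphenyl)-4-oxochromen-8-yl]-4-hydroxyphenyl}chromen-4-one
Product: 14 5,7-bis(benzyloxy)-2-{2-[5,7-dimethoxy-2-(4-methoxyphenyl)-4-oxochromen-8-yl]-4-methoxyphenyl}chromen-4-one
Conditions: MeI, K2CO3, acetone, reflux
Reagents that add atoms: iodomethane, CI
Why: Williamson O-methylation meets a single free hydroxyl group, the unhindered C4' phenol, since every other oxygen is still an ether.

Step 8
Reactants: 14 5,7-bis(benzyloxy)-2-{2-[5,7-dimethoxy-2-(4-methoxyphenyl)-4-oxochromen-8-yl]-4-methoxyphenyl}chromen-4-one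
Product: 15 5,7-dihydroxy-2-{2-[5-hydroxy-7-methoxy-2-(4-methoxyphenyl)-4-oxochromen-8-yl]-4-methoxyphenyl}chromen-4-one (CNP0114008.0)
Conditions: BCl3 (8 equiv), pentamethylbenzene (6 equiv), CH2Cl2, −78 to 0 °C; MeOH, then aq. HCl work-up
Reagents that add atoms: none
Why: In this Lewis-acid ether cleavage BCl3 bound to the two C4-type carbonyl oxygens cleaves the peri 5-O-benzyl and 5''-O-methyl ethers through six-membered chelates, ionises the 7-O-benzyl ether to a cation that pentamethylbenzene captures, and should leave the three non-chelated aryl methyl ethers intact at or below 0 °C.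

Compound list
1 | 5,7,4'-trimethoxyflavone | COc1ccc(-c2cc(=O)c3c(OC)cc(OC)cc3o2)cc1 | starting material
2 | 8-iodo-5,7-dimethoxy-2-(4-methoxyphenyl)chromen-4-one | COc1ccc(-c2cc(=O)c3c(OC)cc(OC)c(I)c3o2)cc1 | intermediate
3 | (±)-but-3-yn-2-ol | CC(O)C#C | starting material
4 | (±)-8-(3-hydroxybut-1-yn-1-yl)-5,7-dimethoxy-2-(4-methoxyphenyl)chromen-4-one | COc1ccc(-c2cc(=O)c3c(OC)cc(OC)c(C#CC(C)O)c3o2)cc1 | intermediate
5 | 5,7-dimethoxy-2-(4-methoxyphenyl)-8-(3-oxobut-1-yn-1-yl)chromen-4-one | COc1ccc(-c2cc(=O)c3c(OC)cc(OC)c(C#CC(C)=O)c3o2)cc1 | intermediate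
6 | N,N-dimethylformamide dimethyl acetal | COC(OC)N(C)C | starting material
7 | 8-[(E)-5-(dimethylamino)-3-oxopent-4-en-1-yn-1-yl]-5,7-dimethoxy-2-(4-methoxyphenyl)chromen-4-one | COc1ccc(-c2cc(=O)c3c(OC)cc(OC)c(C#CC(=O)/C=C/N(C)C)c3o2)cc1 | intermediate (not isolated)
8 | 2-[5,7-dimethoxy-2-(4-methoxyphenyl)-4-oxochromen-8-yl]-4H-pyran-4-one | O=c1ccoc(-c2c(OC)cc(OC)c3c(=O)cc(-c4ccc(OC)cc4)oc23)c1 | intermediate
9 | 5,7-dihydroxy-2-methylchromen-4-one | Cc1cc(=O)c2c(O)cc(O)cc2o1 | starting material
10 | 5,7-bis(benzyloxy)-2-methylchromen-4-one | Cc1cc(=O)c2c(OCc3ccccc3)cc(OCc3ccccc3)cc2o1 | intermediate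
11 | lithium 5,7-bis(benzyloxy)-2-methylidene-2H-chromen-4-olate | [Li+].C=C1C=C([O-])c2c(OCc3ccccc3)cc(OCc3ccccc3)cc2O1 | intermediate (not isolated)
12 | (E)-6-[5,7-bis(benzyloxy)-4-oxochromen-2-yl]-1-[5,7-dimethoxy-2-(4-methoxyphenyl)-4-oxochromen-8-yl]hex-4-ene-1,3-dione, present as its lithium β-diketonate, drawn neutral | COc1ccc(-c2cc(=O)c3c(OC)cc(OC)c(C(=O)CC(=O)/C=C/Cc4cc(=O)c5c(OCc6ccccc6)cc(OCc6ccccc6)cc5o4)c3o2)cc1 | intermediate (not isolated)
13 | 5,7-bis(benzyloxy)-2-{2-[5,7-dimethoxy-2-(4-methoxyphenyl)-4-oxochromen-8-yl]-4-hydroxyphenyl}chromen-4-one | COc1ccc(-c2cc(=O)c3c(OC)cc(OC)c(-c4cc(O)ccc4-c4cc(=O)c5c(OCc6ccccc6)cc(OCc6ccccc6)cc5o4)c3o2)cc1 | intermediate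
14 | 5,7-bis(benzyloxy)-2-{2-[5,7-dimethoxy-2-(4-methoxyphenyl)-4-oxochromen-8-yl]-4-methoxyphenyl}chromen-4-one | COc1ccc(-c2cc(=O)c3c(OC)cc(OC)c(-c4cc(OC)ccc4-c4cc(=O)c5c(OCc6ccccc6)cc(OCc6ccccc6)cc5o4)c3o2)cc1 | intermediate
15 | 5,7-dihydroxy-2-{2-[5-hydroxy-7-methoxy-2-(4-methoxyphenyl)-4-oxochromen-8-yl]-4-methoxyphenyl}chromen-4-one | COc1ccc(-c2cc(=O)c3c(O)cc(OC)c(-c4cc(OC)ccc4-c4cc(=O)c5c(O)cc(O)cc5o4)c3o2)cc1 | target

Total step count: 8. Longest linear sequence: 7 (steps 1, 2, 3, 4, 6, 7, 8).

Steps most likely to fail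

1. Step 6 (new method).
   - Risk: Carbonyl addition at C4 of the pyranone may outrun conjugate addition. The sequence may also stall after ring opening, because the aryl ketone is tied up in a β-diketonate and shielded by two ortho substituents, or the chain may reclose through oxygen instead of carbon.
   - Fallback: This uses known chemistry, and the central ring is bought instead of built. It sets out from 2. Suzuki–Miyaura coupling with commercial (2-formyl-5-methoxyphenyl)boronic acid (Pd(OAc)2, SPhos, K3PO4, toluene–H2O, 90 °C) should give 2-[5,7-dimethoxy-2-(4-methoxyphenyl)-4-oxochromen-8-yl]-4-methoxybenzaldehyde F1. Claisen–Schmidt condensation with commercial 1-[2,4-bis(benzyloxy)-6-hydroxyphenyl]ethanone (KOH, EtOH–THF, rt) should give (E)-1-[2,4-bis(benzyloxy)-6-hydroxyphenyl]-3-{2-[5,7-dimethoxy-2-(4-methoxyphenyl)-4-oxochromen-8-yl]-4-methoxyphenyl}prop-2-en-1-one F2. Oxidative cyclisation of this 2'-hydroxychalcone (cat. I2, DMSO, 120 °C) closes the chromone and comes back to the route at 14, bypassing 13 and step 7.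

2. Step 4.
   - Risk: Liberated methanol or dimethylamine may consume the triple bond, the ynone may oligomerise before the acetyl group condenses, or the ring closure in acid may be incomplete.
   - Fallback: The alkyne is masked on purpose and the one-carbon unit is brought in by a Claisen condensation. It sets out from 5. Aza-Michael addition of pyrrolidine (EtOH, rt) should give 8-[(E)-3-oxo-1-(pyrrolidin-1-yl)but-1-en-1-yl]-5,7-dimethoxy-2-(4-methoxyphenyl)chromen-4-one F3. Its only enolisable position is the methyl group. Deprotonation with LiN(SiMe3)2 (THF, −78 °C) and formylation with ethyl formate should give (E)-5-[5,7-dimethoxy-2-(4-methoxyphenyl)-4-oxochromen-8-yl]-3-oxo-5-(pyrrolidin-1-yl)pent-4-enal F4. Warm aqueous HCl in THF hydrolyses the vinylogous amide and cyclodehydrates the resulting 1,3,5-tricarbonyl compound, coming back to the route at 8.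

3. Step 8.
   - Risk: The non-chelated 7-O-benzyl ether may cleave incompletely at temperatures where the methyl ethers are safe. The 7''-, 4'- or 4'''-methyl ethers may erode on warming, or the freed phloroglucinol-type ring may be C-benzylated.
   - Fallback: Two orthogonal deprotections replace the single Lewis-acid operation. It sets out from 14. Hydrogenolysis (H2, Pd/C, EtOAc–THF, rt) should give 2-{2-[5,7-dimethoxy-2-(4-methoxyphenyl)-4-oxochromen-8-yl]-4-methoxyphenyl}-5,7-dihydroxychromen-4-one F5. Chelation-controlled demethylation of the peri 5''-methoxy group alone (MgI2, THF, reflux) then comes back to the route at 15.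

Further compounds
F1 | step 6 | 2-[5,7-dimethoxy-2-(4-methoxyphenyl)-4-oxochromen-8-yl]-4-methoxybenzaldehyde | COc1ccc(-c2cc(=O)c3c(OC)cc(OC)c(-c4cc(OC)ccc4C=O)c3o2)cc1
F2 | step 6 | (E)-1-[2,4-bis(benzyloxy)-6-hydroxyphenyl]-3-{2-[5,7-dimethoxy-2-(4-methoxyphenyl)-4-oxochromen-8-yl]-4-methoxyphenyl}prop-2-en-1-one | COc1ccc(-c2cc(=O)c3c(OC)cc(OC)c(-c4cc(OC)ccc4/C=C/C(=O)c4c(O)cc(OCc5ccccc5)cc4OCc4ccccc4)c3o2)cc1
F3 | step 4 | 8-[(E)-3-oxo-1-(pyrrolidin-1-yl)but-1-en-1-yl]-5,7-dimethoxy-2-(4-methoxyphenyl)chromen-4-one | COc1ccc(-c2cc(=O)c3c(OC)cc(OC)c(/C(=C\C(C)=O)N4CCCC4)c3o2)cc1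
F4 | step 4 | (E)-5-[5,7-dimethoxy-2-(4-methoxyphenyl)-4-oxochromen-8-yl]-3-oxo-5-(pyrrolidin-1-yl)pent-4-enal | COc1ccc(-c2cc(=O)c3c(OC)cc(OC)c(/C(=C\C(=O)CC=O)N4CCCC4)c3o2)cc1
F5 | step 8 | 2-{2-[5,7-dimethoxy-2-(4-methoxyphenyl)-4-oxochromen-8-yl]-4-methoxyphenyl}-5,7-dihydroxychromen-4-one | COc1ccc(-c2cc(=O)c3c(OC)cc(OC)c(-c4cc(OC)ccc4-c4cc(=O)c5c(O)cc(O)cc5o4)c3o2)cc1
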